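**Retrosynthetic overview**
1. The strategy rests on the ketal carbon C1 of the 2,8-dioxabicyclo[3.2.1]octane: it carries O2 (the oxygen on C3), O8 and the side chain, and reaches C5 only through the unsubstituted C7H2–C6H2 bridge. C1 is therefore treated as the ester carbonyl of the side-chain acid on the C3 hydroxyl, and C6–C7 as an ethylene unit added across C1/C5.
2. Disconnections: C5–O8, C5–C6 and C1–C7 (ester carbonyl ylide from a C5 α-diazo ester plus tert-butyl acrylate, the acrylate carboxyl being removed afterwards); then O2–C1 (esterification); then C4–C5 (D-tartrate acetonide enolate plus methyl glyoxylate).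
3. Side-chain acid: (S)-2-methyl-3-phenylpropanoic acid → aldehyde → isopropenyl carbinol → Johnson–Claisen rearrangement (E alkene, brings in C1 and C1').
4. Ring order: the dioxane ring C1–O2–C3–C4–C5–O8 closes first (as the ylide) and the oxolane ring C1–C7–C6–C5–O8 second (cycloaddition), both in step 13; no ring is made later.
5. Two protective measures: the C5 carbonyl is held as its tosylhydrazone while the acetonide is exchanged onto a dithiol, and the bridge tert-butyl ester is cleaved without protic acid to spare the side-chain alkene.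

Key step: step 13

Assumption: the locants C1–C8 of the 2,8-dioxabicyclo[3.2.1]octane are also used for the corresponding atoms of the open-chain precursors; primed locants are side-chain atoms.

**Step 1**
Reactants: 1 (S)-2-methyl-3-phenylpropanoic acid
Product: 2 (S)-2-methyl-3-phenylpropan-1-ol
Conditions: LiAlH4, THF, 0 °C to rt; aqueous work-up
Reagents that add atoms: none
Why: Hydride reduction of the carboxylic acid to the primary alcohol; the stereocentre is not enolised under these conditions and should be kept.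

**Step 2**
Reactants: 2 (S)-2-methyl-3-phenylpropan-1-ol
Product: 3 (S)-2-methyl-3-phenylpropanal
Conditions: TEMPO (cat.), PhI(OAc)2, CH2Cl2, rt; used at once
Reagents that add atoms: none
Why: Oxoammonium-mediated (TEMPO/PhI(OAc)2) oxidation stops at the aldehyde under non-basic conditions, so the α-stereocentre should not epimerise.

**Step 3**
Reactants: 3 (S)-2-methyl-3-phenylpropanal; 4 isopropenylmagnesium bromide
Product: 5 (3RS,4S)-2,4-dimethyl-5-phenylpent-1-en-3-ol
Conditions: THF, −78 to 0 °C; aqueous work-up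
Reagents that add atoms: none
Why: Grignard addition to the aldehyde; the new carbinol centre forms as a mixture, which is harmless because it is consumed as the migration origin in step 4.

**Step 4**
Reactants: 5 (3RS,4S)-2,4-dimethyl-5-phenylpent-1-en-3-ol; 6 triethyl orthoacetate
Product: 8 ethyl (S,E)-4,6-dimethyl-7-phenylhept-4-enoate, via mixed ketene acetal 7 (not isolated)
Conditions: 6 (excess), EtCO2H (cat.), 140 °C, ethanol distilled off
Reagents that add atoms: none
Why: Johnson–Claisen rearrangement: acid-catalysed exchange gives ketene acetal 7, whose chair transition state places the CH(CH3)CH2Ph group pseudo-equatorial, so both carbinol epimers should give the E trisubstituted alkene while the neighbouring stereocentre is untouched.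

**Step 5**
Reactants: 8 ethyl (S,E)-4,6-dimethyl-7-phenylhept-4-enoate
Product: 9 (S,E)-4,6-dimethyl-7-phenylhept-4-enoic acid
Conditions: LiOH, THF/MeOH/H2O, rt; then 1 M HCl
Reagents that add atoms: lithium hydroxide, [Li+].[OH-]
Why: Saponification of the ethyl ester; no stereocentre lies α to a carbonyl, so nothing can epimerise.

**Step 6**
Reactants: 10 dimethyl (4S,5S)-2,2-dimethyl-1,3-dioxolane-4,5-dicarboxylate (dimethyl 2,3-O-isopropylidene-D-tartrate); 11 methyl glyoxylate
Product: 13 dimethyl (4R,5S)-4-(1-hydroxy-2-methoxy-2-oxoethyl)-2,2-dimethyl-1,3-dioxolane-4,5-dicarboxylate (both carbinol epimers), via lithium enolate 12 (not isolated)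
Conditions: LiN(iPr)2 (LDA), THF, −78 °C, 10 min; then 11 (freshly distilled), −78 °C; AcOH quench at −78 °C
Reagents that add atoms: none
Why: Aldol addition of the tartrate acetonide lithium enolate, made and used at −78 °C to outrun β-elimination of the ring oxygen; the glyoxylate should enter the dioxolane enolate anti to the neighbouring C3 ester, which sets the quaternary C4 with the two ring esters cis, and both C5 carbinol epimers serve.

**Step 7**
Reactants: 13 aldol adduct
Product: 14 dimethyl (4S,5S)-4-(2-methoxy-2-oxoacetyl)-2,2-dimethyl-1,3-dioxolane-4,5-dicarboxylate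
Conditions: DMP, CH2Cl2, rt
Reagents that add atoms: none
Why: Dess–Martin oxidation of the secondary α-hydroxy ester merges both carbinol epimers into one α-keto ester; C4 is quaternary and cannot epimerise.

**Step 8**
Reactants: 14 α-keto ester acetonide
Product: 15 dimethyl (4R,5S)-4-{2-methoxy-2-oxo-1-[2-(4-methylbenzenesulfonyl)hydrazinylidene]ethyl}-2,2-dimethyl-1,3-dioxolane-4,5-dicarboxylate
Conditions: TsNHNH2, toluene, 4 Å MS, 80 °C
Reagents that add atoms: 4-methylbenzenesulfonohydrazide, Cc1ccc(cc1)S(=O)(=O)NN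
Why: Condensation of the activated, non-enolisable α-keto ester with tosylhydrazide to the sulfonylhydrazone; it is done while the diol is still locked in the acetonide, so the hindered ketone can be heated without lactonisation or α-ketol shift and the carbonyl is masked before any thiol is used.

**Step 9**
Reactants: 15 tosylhydrazone acetonide
Product: 16 trimethyl (1S,2R)-1,2-dihydroxy-3-[2-(4-methylbenzenesulfonyl)hydrazinylidene]propane-1,2,3-tricarboxylate (C3,C4-diol with C5 as tosylhydrazone)
Conditions: HS(CH2)3SH, BF3·OEt2, CH2Cl2, −20 to 0 °C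
Reagents that add atoms: none
Why: Lewis acid-mediated transketalisation onto the dithiol (acetonide to 2,2-dimethyl-1,3-dithiane) frees the diol without water or protic acid; C5 is no longer a ketone, so it cannot be thioketalised, and its hydrazono ester is a poor acceptor for γ-lactonisation by the C3 hydroxyl.

**Step 10**
Reactants: 16 diol tosylhydrazone
Product: 17 trimethyl (1S,2R)-3-diazo-1,2-dihydroxypropane-1,2,3-tricarboxylate
Conditions: Et3N, CH2Cl2, 0 °C to rt, dark
Reagents that add atoms: none
Why: Base-induced loss of sulfinate from the tosylhydrazone anion (Bamford–Stevens reaction), which for an α-keto ester hydrazone should run at room temperature with an amine base because the diazo ester formed is acceptor-stabilised.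

**Step 11**
Reactants: 17 diazo diol; 9 (S,E)-4,6-dimethyl-7-phenylhept-4-enoic acid
Product: 18 trimethyl (1S,2R)-3-diazo-1-{[(4E,6S)-4,6-dimethyl-7-phenylhept-4-enoyl]oxy}-2-hydroxypropane-1,2,3-tricarboxylate
Conditions: DCC, DMAP (cat.), CH2Cl2, 0 °C to rt
Reagents that add atoms: none
Why: Steglich esterification; the secondary C3 hydroxyl should be acylated in preference to the fully substituted tertiary C4 hydroxyl, and the electron-poor diazo ester without α-hydrogen tolerates the weak acid and DMAP.

**Step 12**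
Reactants: 18 diazo hydroxy ester
Product: 19 trimethyl (1S,2R)-3-diazo-1-{[(4E,6S)-4,6-dimethyl-7-phenylhept-4-enoyl]oxy}-2-[(trimethylsilyl)oxy]propane-1,2,3-tricarboxylate
Conditions: 1-(trimethylsilyl)imidazole, CH2Cl2, rt to 40 °C
Reagents that add atoms: 1-(trimethylsilyl)imidazole, C[Si](C)(C)n1ccnc1
Why: Neutral silylation with a silyl imidazole, strong enough for the hindered tertiary hydroxyl and free of the acid or Lewis acid that would destroy the diazo ester; it removes the O–H insertion pathway and adds the bulk that shields one face in step 13.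

**Step 13**
Reactants: 19 acyclic α-diazo ester; 20 tert-butyl acrylate
Product: 22 7-tert-butyl 3,4,5-trimethyl (1S,3S,4S,5R,7RS)-1-[(3E,5S)-3,5-dimethyl-6-phenylhex-3-en-1-yl]-4-[(trimethylsilyl)oxy]-2,8-dioxabicyclo[3.2.1]octane-3,4,5,7-tetracarboxylate (any C6 regioisomer and both bridge epimers are carried on together), via carbonyl ylide 21 (not isolated)
Conditions: Rh2(OAc)4 (5 mol %), 20 (10 equiv), benzene, reflux, slow addition of 19
Reagents that add atoms: none
Why: Rh2(OAc)4 should convert the diazo ester into a rhodium carbenoid at C5, which is captured by the carbonyl oxygen of the C3 acyloxy group (C5–O8 bond, six-membered closure by attack of the ester oxygen on the carbenoid) to give the cyclic carbonyl ylide 21, i.e. the 1,3-dioxane ring C1–O2–C3–C4–C5–O8. The ylide then adds suprafacially to the acrylate in an intermolecular 1,3-dipolar cycloaddition (C5–C6 and C1–C7 bonds), which closes the oxolane ring C1–C7–C6–C5–O8 and with it the whole 2,8-dioxabicyclo[3.2.1]octane; the closest known reaction type is the tandem carbonyl ylide formation/cycloaddition of ester-derived ylides with electron-poor π bonds. C1 and C5 are set together by the ylide face that is attacked: the acrylate should approach syn to C3–H and the C4 ester and anti to the C3 ester and the bulky C4 trimethylsilyloxy group next to the reacting C5, which gives (1S,5R). Nucleophilic C5 is expected to bond to the unsubstituted acrylate terminus, but regiochemistry and endo/exo orientation are not needed because the bridge carboxyl is removed later. The silylated quaternary C4 excludes O–H insertion and 1,2-hydrogen shift, and slow addition into excess acrylate should hold back proton transfer from C1' within the ylide, carbenoid dimerisation and any reaction with the short-tethered, electron-rich side-chain alkene.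

**Step 14**
Reactants: 22 cycloadduct
Product: 24 (1S,3S,4S,5R,7RS)-1-[(3E,5S)-3,5-dimethyl-6-phenylhex-3-en-1-yl]-3,4,5-tris(methoxycarbonyl)-4-[(trimethylsilyl)oxy]-2,8-dioxabicyclo[3.2.1]octane-7-carboxylic acid, via trimethylsilyl ester 23 (not isolated)
Conditions: TMSOTf, 2,6-lutidine, CH2Cl2, 0 °C to rt; then pH 7 phosphate buffer; crude acid used directly
Reagents that add atoms: none
Why: Silyl triflate-mediated cleavage of the tert-butyl ester (alkyl–oxygen fission to 2-methylpropene, silyl ester 23 being hydrolysed on work-up) sets the bridge ester apart from the three methyl esters without a strong protic acid, which could protonate the trisubstituted side-chain alkene; the ketal and the tertiary silyl ether should be kept.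

**Step 15**
Reactants: 24 bridge carboxylic acid
Product: 25 7-(1,3-dioxoisoindolin-2-yl) 3,4,5-trimethyl (1S,3S,4S,5R,7RS)-1-[(3E,5S)-3,5-dimethyl-6-phenylhex-3-en-1-yl]-4-[(trimethylsilyl)oxy]-2,8-dioxabicyclo[3.2.1]octane-3,4,5,7-tetracarboxylate
Conditions: N-hydroxyphthalimide, DIC, DMAP (cat.), CH2Cl2, rt
Reagents that add atoms: N-hydroxyphthalimide, O=C1N(O)C(=O)c2ccccc12
Why: Carbodiimide coupling to the redox-active N-(acyloxy)phthalimide; the C4 silyl ether keeps the activated ester of any C6 regioisomer from lactonising onto O4.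

**Step 16**
Reactants: 25 N-(acyloxy)phthalimide
Product: 26 trimethyl (1S,3S,4S,5R)-1-[(3E,5S)-3,5-dimethyl-6-phenylhex-3-en-1-yl]-4-[(trimethylsilyl)oxy]-2,8-dioxabicyclo[3.2.1]octane-3,4,5-tricarboxylate
Conditions: Ru(bpy)3Cl2 (2 mol %), Hantzsch ester, t-BuSH (excess), blue LEDs, degassed DMF, rt
Reagents that add atoms: none
Why: Photoreductive decarboxylation of the N-(acyloxy)phthalimide (Okada-type, Barton-like radical decarboxylation): single-electron reduction fragments the ester to CO2 and the secondary bridge radical, which the thiol at high concentration should quench by hydrogen-atom transfer faster than 5-exo or 6-endo cyclisation onto the side-chain alkene, so that all regio- and stereoisomers converge on the C6H2–C7H2 bridge.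

**Step 17**
Reactants: 26 trimethyl ester silyl ether
Product: 27 (1S,3S,4S,5R)-1-[(3E,5S)-3,5-dimethyl-6-phenylhex-3-en-1-yl]-4-hydroxy-2,8-dioxabicyclo[3.2.1]octane-3,4,5-tricarboxylic acid (target)
Conditions: 1 M aq. KOH, 1,4-dioxane, 80 °C; then 1 M HCl
Reagents that add atoms: potassium hydroxide, [K+].[OH-]
Why: Hydroxide saponification of the three methyl esters with concurrent loss of the silyl ether; C3, the only hydrogen-bearing centre α to a carbonyl, already has its carboxyl in the favoured equatorial position, so no epimerisation is expected.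

**Compound list**
1 | (S)-2-methyl-3-phenylpropanoic acid | OC(=O)[C@@H](C)Cc1ccccc1 | starting material
2 | (S)-2-methyl-3-phenylpropan-1-ol | OC[C@@H](C)Cc1ccccc1 | intermediate
3 | (S)-2-methyl-3-phenylpropanal | O=C[C@@H](C)Cc1ccccc1 | intermediate
4 | isopropenylmagnesium bromide | C=C(C)[Mg]Br | starting material
5 | (3RS,4S)-2,4-dimethyl-5-phenylpent-1-en-3-ol | C=C(C)C(O)[C@@H](C)Cc1ccccc1 | intermediate
6 | triethyl orthoacetate | CC(OCC)(OCC)OCC | starting material
7 | mixed ketene acetal (1-ethoxyvinyl ether of 5) | C=C(OCC)OC(C(C)=C)[C@@H](C)Cc1ccccc1 | intermediate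
8 | ethyl (S,E)-4,6-dimethyl-7-phenylhept-4-enoate | CCOC(=O)CC/C(C)=C/[C@@H](C)Cc1ccccc1 | intermediate
9 | (S,E)-4,6-dimethyl-7-phenylhept-4-enoic acid | OC(=O)CC/C(C)=C/[C@@H](C)Cc1ccccc1 | intermediate
10 | dimethyl (4S,5S)-2,2-dimethyl-1,3-dioxolane-4,5-dicarboxylate | COC(=O)[C@H]1OC(C)(C)O[C@@H]1C(=O)OC | starting material
11 | methyl glyoxylate | COC(=O)C=O | starting material
12 | lithium enolate of 10 | [Li+].COC([O-])=C1OC(C)(C)O[C@@H]1C(=O)OC | intermediate
13 | dimethyl (4R,5S)-4-(1-hydroxy-2-methoxy-2-oxoethyl)-2,2-dimethyl-1,3-dioxolane-4,5-dicarboxylate (carbinol epimers) | COC(=O)C(O)[C@@]1(C(=O)OC)OC(C)(C)O[C@@H]1C(=O)OC | intermediate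
14 | dimethyl (4S,5S)-4-(2-methoxy-2-oxoacetyl)-2,2-dimethyl-1,3-dioxolane-4,5-dicarboxylate | COC(=O)C(=O)[C@@]1(C(=O)OC)OC(C)(C)O[C@@H]1C(=O)OC | intermediate
15 | tosylhydrazone of 14, (4R,5S) | COC(=O)C(=NNS(=O)(=O)c1ccc(C)cc1)[C@@]1(C(=O)OC)OC(C)(C)O[C@@H]1C(=O)OC | intermediate
16 | trimethyl (1S,2R)-1,2-dihydroxy-3-[2-(4-methylbenzenesulfonyl)hydrazinylidene]propane-1,2,3-tricarboxylate | COC(=O)C(=NNS(=O)(=O)c1ccc(C)cc1)[C@](O)(C(=O)OC)[C@@H](C(=O)OC)O | intermediate
17 | trimethyl (1S,2R)-3-diazo-1,2-dihydroxypropane-1,2,3-tricarboxylate | COC(=O)C(=[N+]=[N-])[C@](O)(C(=O)OC)[C@@H](C(=O)OC)O | intermediate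
18 | trimethyl (1S,2R)-3-diazo-1-{[(4E,6S)-4,6-dimethyl-7-phenylhept-4-enoyl]oxy}-2-hydroxypropane-1,2,3-tricarboxylate | COC(=O)C(=[N+]=[N-])[C@](O)(C(=O)OC)[C@@H](C(=O)OC)OC(=O)CC/C(C)=C/[C@@H](C)Cc1ccccc1 | intermediate
19 | trimethyl (1S,2R)-3-diazo-1-{[(4E,6S)-4,6-dimethyl-7-phenylhept-4-enoyl]oxy}-2-[(trimethylsilyl)oxy]propane-1,2,3-tricarboxylate | COC(=O)C(=[N+]=[N-])[C@](O[Si](C)(C)C)(C(=O)OC)[C@@H](C(=O)OC)OC(=O)CC/C(C)=C/[C@@H](C)Cc1ccccc1 | intermediate
20 | tert-butyl acrylate | C=CC(=O)OC(C)(C)C | starting material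
21 | six-membered ester carbonyl ylide | C/C(=C\[C@@H](C)Cc1ccccc1)CCC1=[O+][C-](C(=O)OC)[C@](O[Si](C)(C)C)(C(=O)OC)[C@@H](C(=O)OC)O1 | intermediate
22 | 7-tert-butyl 3,4,5-trimethyl (1S,3S,4S,5R,7RS)-1-[(3E,5S)-3,5-dimethyl-6-phenylhex-3-en-1-yl]-4-[(trimethylsilyl)oxy]-2,8-dioxabicyclo[3.2.1]octane-3,4,5,7-tetracarboxylate | C/C(=C\[C@@H](C)Cc1ccccc1)CC[C@@]12C(C(=O)OC(C)(C)C)C[C@@](C(=O)OC)(O1)[C@](O[Si](C)(C)C)(C(=O)OC)[C@@H](C(=O)OC)O2 | intermediate
23 | trimethylsilyl ester of 24 | C/C(=C\[C@@H](C)Cc1ccccc1)CC[C@@]12C(C(=O)O[Si](C)(C)C)C[C@@](C(=O)OC)(O1)[C@](O[Si](C)(C)C)(C(=O)OC)[C@@H](C(=O)OC)O2 | intermediate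
24 | (1S,3S,4S,5R,7RS)-1-[(3E,5S)-3,5-dimethyl-6-phenylhex-3-en-1-yl]-3,4,5-tris(methoxycarbonyl)-4-[(trimethylsilyl)oxy]-2,8-dioxabicyclo[3.2.1]octane-7-carboxylic acid | C/C(=C\[C@@H](C)Cc1ccccc1)CC[C@@]12C(C(=O)O)C[C@@](C(=O)OC)(O1)[C@](O[Si](C)(C)C)(C(=O)OC)[C@@H](C(=O)OC)O2 | intermediate
25 | N-(acyloxy)phthalimide of 24 | C/C(=C\[C@@H](C)Cc1ccccc1)CC[C@@]12C(C(=O)ON3C(=O)c4ccccc4C3=O)C[C@@](C(=O)OC)(O1)[C@](O[Si](C)(C)C)(C(=O)OC)[C@@H](C(=O)OC)O2 | intermediate
26 | trimethyl (1S,3S,4S,5R)-1-[(3E,5S)-3,5-dimethyl-6-phenylhex-3-en-1-yl]-4-[(trimethylsilyl)oxy]-2,8-dioxabicyclo[3.2.1]octane-3,4,5-tricarboxylate | C/C(=C\[C@@H](C)Cc1ccccc1)CC[C@@]12CC[C@@](C(=O)OC)(O1)[C@](O[Si](C)(C)C)(C(=O)OC)[C@@H](C(=O)OC)O2 | intermediate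
27 | (1S,3S,4S,5R)-1-[(3E,5S)-3,5-dimethyl-6-phenylhex-3-en-1-yl]-4-hydroxy-2,8-dioxabicyclo[3.2.1]octane-3,4,5-tricarboxylic acid | C/C(=C\[C@@H](C)Cc1ccccc1)CC[C@@]12CC[C@@](C(=O)O)(O1)[C@](O)(C(=O)O)[C@@H](C(=O)O)O2 | target

**Step count**
Total: 17 steps. Longest linear sequence: 12 steps (steps 6–17 from 10; the side-chain branch, steps 1–5 then 11–17, is equally long).

**Steps most likely to fail, with fallbacks**

Step 13. The mono-activated alkene may intercept ylide 21 more slowly than the ylide decays by proton transfer from C1' or by dimerisation, and attack on the shielded face would give the wrong C1/C5 pair. The fallback sets out from 19 and uses the more reactive alkyne dipolarophile tert-butyl propiolate under the same Rh2(OAc)4 catalysis. This should give the 2,8-dioxabicyclo[3.2.1]oct-6-ene 7-tert-butyl ester F1. Its strained, electron-poor C6=C7 bond is then reduced chemoselectively with diimide (2-nitrobenzenesulfonohydrazide, Et3N, CH2Cl2, rt), which should leave the unstrained trisubstituted side-chain alkene alone. The route is rejoined at 22.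

Step 16. The bridge radical may cyclise onto the side-chain alkene before it is reduced, or thiyl radicals may add reversibly to that alkene and erode its E geometry. The fallback avoids a long-lived bridge radical. It sets out from 19 and uses (E)-1,2-bis(phenylsulfonyl)ethene as an acetylene equivalent in the Rh2(OAc)4 cycloaddition, giving the 6,7-bis(phenylsulfonyl) cycloadduct F2. Buffered reductive elimination (Na/Hg, Na2HPO4, THF/MeOH, −20 °C) expels both sulfinates, the transient radical or anion losing its vicinal sulfonyl group far faster than it could cyclise. This gives the 2,8-dioxabicyclo[3.2.1]oct-6-ene triester F3. Diimide reduction of the strained disubstituted C6=C7 bond then rejoins the route at 26.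

Step 9. The electron-poor acetonide may resist ionisation at the low temperature needed, and warming may bring on γ-lactonisation or attack on the hydrazone. The fallback keeps C5 at the alcohol level until the acetonide is gone. It sets out from 13, whose C5 hydroxyl is silylated (TBSOTf, 2,6-lutidine) to the C5 tert-butyldimethylsilyl ether F4. With no C=O or C=N at C5, the same dithiol/BF3·OEt2 exchange can be run warmer to give the C3,C4-diol F5. Steglich acylation with 9 gives the C3 ester F6, and HF·pyridine removes the silyl group to give the C5 alcohol F7. Dess–Martin oxidation gives the α-keto ester F8, and tosylhydrazide condensation (THF, 50 °C) gives the tosylhydrazone F9. Et3N in CH2Cl2 then rejoins the route at 18.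

**Further compounds**
F1 | step 13 | 7-tert-butyl 3,4,5-trimethyl (1S,3S,4S,5R)-1-[(3E,5S)-3,5-dimethyl-6-phenylhex-3-en-1-yl]-4-[(trimethylsilyl)oxy]-2,8-dioxabicyclo[3.2.1]oct-6-ene-3,4,5,7-tetracarboxylate | C/C(=C\[C@@H](C)Cc1ccccc1)CC[C@@]12C(C(=O)OC(C)(C)C)=C[C@@](C(=O)OC)(O1)[C@](O[Si](C)(C)C)(C(=O)OC)[C@@H](C(=O)OC)O2
F2 | step 16 | trimethyl 1-[(3E,5S)-3,5-dimethyl-6-phenylhex-3-en-1-yl]-6,7-bis(phenylsulfonyl)-4-[(trimethylsilyl)oxy]-2,8-dioxabicyclo[3.2.1]octane-3,4,5-tricarboxylate | C/C(=C\[C@@H](C)Cc1ccccc1)CC[C@@]12C(S(=O)(=O)c3ccccc3)C(S(=O)(=O)c3ccccc3)[C@@](C(=O)OC)(O1)[C@](O[Si](C)(C)C)(C(=O)OC)[C@@H](C(=O)OC)O2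
F3 | step 16 | trimethyl 1-[(3E,5S)-3,5-dimethyl-6-phenylhex-3-en-1-yl]-4-[(trimethylsilyl)oxy]-2,8-dioxabicyclo[3.2.1]oct-6-ene-3,4,5-tricarboxylate | C/C(=C\[C@@H](C)Cc1ccccc1)CC[C@@]12C=C[C@@](C(=O)OC)(O1)[C@](O[Si](C)(C)C)(C(=O)OC)[C@@H](C(=O)OC)O2
F4 | step 9 | C5 tert-butyldimethylsilyl ether of aldol adduct 13 | COC(=O)C(O[Si](C)(C)C(C)(C)C)[C@@]1(C(=O)OC)OC(C)(C)O[C@@H]1C(=O)OC
F5 | step 9 | C5-silyloxy C3,C4-diol triester | COC(=O)C(O[Si](C)(C)C(C)(C)C)[C@](O)(C(=O)OC)[C@@H](C(=O)OC)O
F6 | step 9 | C5-silyloxy C3 ester of the side-chain acid | COC(=O)C(O[Si](C)(C)C(C)(C)C)[C@](O)(C(=O)OC)[C@@H](C(=O)OC)OC(=O)CC/C(C)=C/[C@@H](C)Cc1ccccc1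
F7 | step 9 | C5 alcohol C3 ester | COC(=O)C(O)[C@](O)(C(=O)OC)[C@@H](C(=O)OC)OC(=O)CC/C(C)=C/[C@@H](C)Cc1ccccc1
F8 | step 9 | C5 α-keto ester C3 ester | COC(=O)C(=O)[C@](O)(C(=O)OC)[C@@H](C(=O)OC)OC(=O)CC/C(C)=C/[C@@H](C)Cc1ccccc1
F9 | step 9 | tosylhydrazone of F8 | COC(=O)C(=NNS(=O)(=O)c1ccc(C)cc1)[C@](O)(C(=O)OC)[C@@H](C(=O)OC)OC(=O)CC/C(C)=C/[C@@H](C)Cc1ccccc1
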